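## Analysis of the target

Target 56 is an ester of two terpenoid halves. The lactone half is a cis-fused 1-oxo-2-benzoxepine: cyclohexane ring A is fused through C-5a and C-9a to the seven-membered lactone ring B, which holds the C-4=C-5 alkene and the C-4 carboxylic acid. The acyl half is cyclohexene ring C, which carries an (E)-2-(hydroxymethyl)acrylate on C-1′ and is joined through that carboxyl to the CH2O group on C-9.

Ring A has four contiguous stereocentres, C-5a (R), C-6 (S), C-9 (R) and C-9a (S). The lactone carbonyl on C-9a and the alkenyl carbon on C-5a are cis, the isopropyl group on C-6 is trans to the C-5a–C-5 bond, and the tertiary hydroxyl on C-9 is cis to the lactone carbonyl with its CH2O arm on the other face. Ring C has C-1′ (R) and C-6′ (S) with side chain and isopropyl cis. The two isopropyl carbons therefore have the same absolute sense but opposite relations to their neighbours, and the halves need separate stereocontrol.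

The sensitive points are the β-hydroxy lactone (retro-aldol, dehydration), two 2-(oxymethyl)acrylate units, the doubly allylic C-1′–H, the allylic alcohols and the free acid. C-9a would epimerise freely if C-9 were ever a ketone next to the C-1 carbonyl. The difficulty lies in the contiguous array on ring A ending in a tertiary carbinol, in a lactone carbonyl that probably sits axial and is not the thermodynamic choice, and in a hindered neopentyl-type ester link.

The strategy rests on the C-5a–C-9a bond of ring A. It joins the carboxyl-bearing C-9a to the alkenyl-bearing C-5a, so C-1(=O)–C-9a–C-5a–C-5=C-4 is a γ,δ-unsaturated acid, the product pattern of a [3,3] shift.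

## Retrosynthetic reasoning

**Deprotection and union.** Target 56 is traced to 55, in which the acid is a tert-butyl ester and the two allylic hydroxyls are 4-methoxybenzyl ethers, all removable in one acidolysis. 55 is cut at the ester C–O bond between the primary hydroxyl of diol 37 and the carboxyl of acid 53. This is the only bond joining the halves, so the cut is fully convergent, and the forward acylation only has to tell a primary from a tertiary hydroxyl.

**Ring B.** 37 comes from 36 by ether cleavage. 36 is opened at C-4=C-5 (ring-closing metathesis of 35) and then at the allylic ester bond O-2–C-3 (alkylation of acid 33 with bromide 34). The ring fixes the alkene geometry, and the cut reduces the bicycle to a cyclohexane acid with a vinyl group.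

**The C-9 carbinol and the oxidation level of C-1.** The C-9–CH2O bond of 33 is cut to ketone 25 and the alkoxymethyl carbanion 29. The carbon must arrive last, from the face opposite the axial arm on the neighbouring carbon. A C-9 ketone beside a C-9a carboxyl derivative would be a β-keto ester, which would enolise, scramble C-9a and quench 29. The carboxyl is therefore held at the alcohol level while the ketone is free (33 from 31 by oxidation; 25 from 24, 23 and acid 22).

**Key disconnection.** In 22 the bond between the carboxyl-bearing and vinyl-bearing carbons is cut and the carboxyl oxygen is reconnected to the vinyl terminus. This gives the ten-membered (Z)-allylic lactone 19 with a single stereocentre. The forward Ireland–Claisen contraction must form this bond with carboxyl and vinyl cis and vinyl trans to isopropyl.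

**Lactone 19.** 19 is opened at the lactone C–O bond to seco acid 17, which comes from 16 and β-keto ester 15. 15 is cut between the ketone carbon and the CH2CO2 unit to acid 12 and malonate 13. 12 goes back through 11 and 10 to (Z)-enoate 9, which is cut at the alkene to aldehyde 7 and phosphonate 8. 7 comes through 6 from 5, which is cut between the stereocentre and its CH2 arm to imide 3 and acrylate 4, and 3 comes from 1 and 2.

**Acyl half.** 53 is traced through 52, 51, 50 and 49 to imide 48, the isopropyl group being an acyl group in disguise. 48 is cut at C-1′–C-6′ and C-4′–C-5′ (Diels–Alder) to triene 45 and dienophile 47. Putting the finished side chain into the diene avoids a β,γ-unsaturated aldehyde on ring C. 45 comes from dienal 42, phosphonoacrylate 43 and alcohol 26; 42 from 39 and 40; 39 from 38 and 26; 47 from 2 and 46. Reagent 29 comes from stannane 28, made from 26 and 27.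

## Alternatives that were turned down

**Alternative 1:** Ring B is disconnected at C-4=C-5, and ring-closing metathesis of the diene ester A2 to the protected oxepinone A1 is made the central step.
- For: it closes the only medium ring with the alkene geometry fixed and is late and mild. On ring formation it is as strong as anything in the chosen route, which uses the same closure as step 21.
- Against: it creates no stereocentre. A2 must already hold all four centres of ring A, so the real problem is only moved.
- Comparison: the chosen strategy supplies what this one presupposes, namely the origin of the C-5a/C-9a pair.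

**Alternative 2:** The C-9a–C-1 and C-5a–C-5 bonds are traced to a cyclobutene. Irradiation of (S)-cryptone A3 with acetylene A4 gives the cis-fused bicyclooctenone A5, and the cyclobutene is then cleaved oxidatively.
- For: one step sets both fusion centres, cis to each other and anti to isopropyl, with the C-9 ketone in place. It reaches the carbocycle in far fewer steps than the thirteen needed here, and on step economy it is clearly stronger.
- Against: cleavage gives two carbons at the same oxidation level that must then be told apart. It also leaves C-9a between a ketone and a formyl or carboxyl group, exactly the 1,3-dicarbonyl in which that centre epimerises. The photochemistry with a gaseous alkyne is harder to scale.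
- Comparison: the chosen route delivers the two carbons already differentiated (carboxyl and vinyl) and keeps C-9 as a ketal until C-1 is reduced.

**Alternative 3:** Ring C is disconnected at C-1′–C-6′ and C-4′–C-5′. Diene A6 and acryloyl oxazolidinone A7 combine under Cu(OTf)2 with a chiral bis(oxazoline) ligand to give the cis imide A8.
- For: it is catalytic, sets both centres of ring C at once, and needs no auxiliary. On that point it is stronger than step 27 of the chosen route.
- Against: it solves the easier half. The acyl group still needs about four steps to become isopropyl, and the side chain has to be grown from the C-1′ CH2O arm through an epimerisable β,γ-unsaturated aldehyde. Ring A is untouched.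
- Comparison: the chosen route uses the same ring-forming logic for ring C as a supporting step, but with the side chain already in the diene, and spends its main risk on the half with four contiguous centres.

Key step: step 13

## Route

Assumption: the configuration is taken exactly as encoded, (5aR,6S,9R,9aS) in the lactone half and (1′R,6′S) in the acyl half, so isopropyl is trans to the neighbouring alkenyl carbon in ring A and cis in ring C.

Step 1
Reactants: 1 3-methylbutanoyl chloride; 2 (4S)-4-benzyl-1,3-oxazolidin-2-one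
Product: 3 (4S)-4-benzyl-3-(3-methylbutanoyl)-1,3-oxazolidin-2-one
Conditions: n-BuLi, THF, −78 °C; then 1
Reagents that add atoms: none
Why: N-acylation of the lithiated oxazolidinone by the acid chloride; no stereocentre is formed.

Step 2
Reactants: 3; 4 tert-butyl prop-2-enoate
Product: 5 tert-butyl (4S)-4-{[(4S)-4-benzyl-2-oxo-1,3-oxazolidin-3-yl]carbonyl}-5-methylhexanoate
Conditions: TiCl3(OiPr), iPr2NEt, CH2Cl2, 0 °C; then 4
Reagents that add atoms: none
Why: Auxiliary-controlled Michael addition of the chelated (Z)-titanium enolate to the acrylate; the benzyl group shields one enolate face, so the new centre should be (S), the same sense as in alkylations of this imide.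

Step 3
Reactants: 5
Product: 6 tert-butyl (4S)-4-(hydroxymethyl)-5-methylhexanoate
Conditions: LiBH4, MeOH (1 equiv), Et2O, 0 °C
Reagents that add atoms: none
Why: Reductive cleavage of the imide, which is much faster than reduction of the hindered tert-butyl ester; auxiliary 2 is returned and the stereocentre is untouched.

Step 4
Reactants: 6
Product: 7 tert-butyl (4S)-4-formyl-5-methylhexanoate
Conditions: Dess–Martin periodinane, NaHCO3, CH2Cl2, 0 °C → rt
Reagents that add atoms: none
Why: Buffered Dess–Martin oxidation keeps the α-branched aldehyde away from amine base; 7 is used at once.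

Step 5
Reactants: 7; 8 methyl [bis(2,2,2-trifluoroethoxy)phosphoryl]acetate
Product: 9 7-tert-butyl 1-methyl (2Z,4S)-4-(propan-2-yl)hept-2-enedioate
Conditions: KN(SiMe3)2, 18-crown-6, THF, −78 °C
Reagents that add atoms: none
Why: Still–Gennari olefination; the electron-poor phosphonate under dissociating conditions eliminates from the kinetic adduct and should give the (Z)-enoate, and the low temperature protects the α-centre.

Step 6
Reactants: 9
Product: 10 tert-butyl (4S,5Z)-7-hydroxy-4-(propan-2-yl)hept-5-enoate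
Conditions: iBu2AlH (2.2 equiv), CH2Cl2, −78 °C
Reagents that add atoms: none
Why: 1,2-Reduction of the methyl enoate to the allylic alcohol; the tert-butyl ester reacts far more slowly at −78 °C for steric reasons.

Step 7
Reactants: 10
Product: 11 tert-butyl (4S,5Z)-7-acetoxy-4-(propan-2-yl)hept-5-enoate
Conditions: Ac2O, pyridine, DMAP (cat.), CH2Cl2, 0 °C
Reagents that add atoms: acetic anhydride, CC(=O)OC(C)=O
Why: O-Acetylation; the acetate survives acid and the homologation and is later removed in the same hydrolysis as the methyl ester.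

Step 8
Reactants: 11
Product: 12 (4S,5Z)-7-acetoxy-4-(propan-2-yl)hept-5-enoic acid
Conditions: TFA/CH2Cl2 (1:3), 0 °C → rt
Reagents that add atoms: none
Why: Acidolysis of the tert-butyl ester through the tert-butyl cation; the primary allylic acetate and the (Z)-alkene should not be affected.

Step 9
Reactants: 12; 13 potassium 3-methoxy-3-oxopropanoate
Product: 15 methyl (6S,7Z)-9-acetoxy-3-oxo-6-(propan-2-yl)non-7-enoate, via acyl imidazole 14 (not isolated)
Conditions: CDI, THF, rt; then 13, MgCl2, Et3N, THF/MeCN, rt → 40 °C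
Reagents that add atoms: none
Why: Malonate half-ester homologation: the acyl imidazole C-acylates the magnesium malonate and decarboxylation gives the β-keto ester.

Step 10
Reactants: 15
Product: 16 methyl {2-[(3S,4Z)-6-acetoxy-3-(propan-2-yl)hex-4-en-1-yl]-1,3-dioxolan-2-yl}acetate
Conditions: (TMSOCH2)2, TMSOTf (cat.), CH2Cl2, −78 → −20 °C
Reagents that add atoms: 1,2-bis(trimethylsilyloxy)ethane, C[Si](C)(C)OCCO[Si](C)(C)C
Why: Aprotic ketalisation with the bis-silyl ether under catalytic TMSOTf; the low temperature spares the allylic acetate, and the ketal removes the acidity between the two carbonyls.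

Step 11
Reactants: 16
Product: 17 {2-[(3S,4Z)-6-hydroxy-3-(propan-2-yl)hex-4-en-1-yl]-1,3-dioxolan-2-yl}acetic acid
Conditions: LiOH, THF/MeOH/H2O, 0 °C → rt; NaH2PO4 to pH 5
Reagents that add atoms: lithium hydroxide, [Li+].[OH-]
Why: Saponification of acetate and methyl ester in one operation; acidification only to pH 5 keeps the ketal.

Step 12
Reactants: 17
Product: 19 (10Z,12S)-12-(propan-2-yl)-1,4,8-trioxaspiro[4.9]tetradec-10-en-7-one, via mixed anhydride 18 (not isolated)
Conditions: 2,4,6-Cl3C6H2COCl, Et3N, THF, rt; then DMAP, toluene, 80 °C, slow addition (about 1 mM)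
Reagents that add atoms: none
Why: Yamaguchi macrolactonisation; the (Z)-alkene and the spiro ketal shorten the end-to-end distance and high dilution suppresses oligomers.

Step 13
Reactants: 19
Product: 22 (6S,7S,8S)-8-(propan-2-yl)-7-vinyl-1,4-dioxaspiro[4.5]decane-6-carboxylic acid, via silyl ketene acetal 20 (not isolated), via silyl ester 21 (not isolated)
Conditions: TBSOTf, Et3N, toluene, −78 → 0 °C; then 100 °C; then K2CO3, MeOH/H2O, rt; work-up at pH 4
Reagents that add atoms: none
Why: Soft enolisation converts lactone 19 into the cyclic silyl ketene acetal 20 without a free β-alkoxy enolate, and on heating 20 undergoes a [3,3] shift in which the ketene-acetal carbon C-6 bonds to the distal alkene carbon C-11 while the allylic O-8–C-9 bond breaks (Ireland–Claisen ring contraction of a macrocyclic lactone, a known reaction type). The six-membered carbocycle is closed by this transannular C–C bond formation, the ten-membered ring shrinking by O-8, C-7 (now the exocyclic carboxyl), C-9 and C-10 (now the vinyl group). Because the ring holds both the ketene-acetal oxygen and the (Z)-alkene substituent on the inside, a chair array would place the connecting chain antiperiplanar across the forming bond, so the shift has to go through a boat-like array, and this puts carboxyl (C-6 of 22) and vinyl (C-7 of 22) cis. The configuration at the vinyl-bearing carbon is controlled by the isopropyl centre: allylic 1,3-strain with the (Z)-alkene keeps its hydrogen in the alkene plane, so the tethered ketene acetal can reach only the face opposite isopropyl and vinyl should end trans to isopropyl. The step needs O-silylation with an intact dioxolane, which the bulky silyl triflate with amine base at low temperature should secure, and facial selectivity, which the (Z)-geometry from step 5 and the single stereocentre should secure. Silyl ester 21 is cleaved by K2CO3 in aqueous methanol and acid 22 is freed at pH 4 so the ketal survives.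

Step 14
Reactants: 22
Product: 23 [(6R,7S,8S)-8-(propan-2-yl)-7-vinyl-1,4-dioxaspiro[4.5]decan-6-yl]methanol
Conditions: LiAlH4, THF, 0 °C → rt
Reagents that add atoms: none
Why: Hydride reduction of the acid to the primary alcohol, done before the ketone is unmasked so that the ring carbon between them never lies between two carbonyl groups.

Step 15
Reactants: 23
Product: 24 (2R,3S,4S)-2-(hydroxymethyl)-4-(propan-2-yl)-3-vinylcyclohexan-1-one
Conditions: PPTS, acetone/H2O (10:1), 50 °C
Reagents that add atoms: water, O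
Why: Acid-catalysed ketal hydrolysis; with the CH2OH arm axial the C-2 hydrogen is equatorial and poorly aligned with the carbonyl, so epimerisation and dehydration should be slow under this weak acid.

Step 16
Reactants: 24
Product: 25 (2R,3S,4S)-4-(propan-2-yl)-2-{[(triethylsilyl)oxy]methyl}-3-vinylcyclohexan-1-one
Conditions: Et3SiCl, imidazole, CH2Cl2, 0 °C
Reagents that add atoms: chlorotriethylsilane, CC[Si](CC)(CC)Cl
Why: O-Silylation; it prevents alkoxide-directed delivery to the wrong face and retro-aldol loss of the arm in the next step.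

Step 17
Reactants: 26 (4-methoxyphenyl)methanol; 27 tributyl(iodomethyl)stannane
Product: 28 tributyl{[(4-methoxybenzyl)oxy]methyl}stannane
Conditions: NaH, THF/DMF, 0 °C → rt
Reagents that add atoms: none
Why: Williamson etherification of the sodium alkoxide with the primary iodide.

Step 18
Reactants: 25; 28
Product: 31 (1R,2R,3S,4S)-2-(hydroxymethyl)-1-{[(4-methoxybenzyl)oxy]methyl}-4-(propan-2-yl)-3-vinylcyclohexan-1-ol, via alkoxymethyllithium 29 (not isolated), via silyl ether adduct 30 (not isolated)
Conditions: 28, n-BuLi, THF, −78 °C; then 25, −78 °C; then PPTS, MeOH, rt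
Reagents that add atoms: none
Why: Tin–lithium exchange gives the α-alkoxy carbanion, a hydroxymethyl anion equivalent, which adds 1,2 to the ketone. Attack along the axial path, anti to the axial silyloxymethyl arm on the neighbouring carbon, should set C-1 as (R) with the new carbon axial and the hydroxyl equatorial and cis to that arm. Methanolic PPTS then removes the triethylsilyl group.

Step 19
Reactants: 31
Product: 33 (1S,2R,5S,6S)-2-hydroxy-2-{[(4-methoxybenzyl)oxy]methyl}-5-(propan-2-yl)-6-vinylcyclohexane-1-carboxylic acid, via aldehyde 32 (not isolated)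
Conditions: TEMPO (cat.), PhI(OAc)2, MeCN/H2O, rt
Reagents that add atoms: water, O
Why: Oxoammonium oxidation of the primary alcohol through the aldehyde hydrate to the acid; the tertiary alcohol and the ether are inert and the medium is not basic, so C-1 should keep its configuration.

Step 20
Reactants: 33; 34 tert-butyl 2-(bromomethyl)prop-2-enoate
Product: 35 2-(tert-butoxycarbonyl)prop-2-en-1-yl (1S,2R,5S,6S)-2-hydroxy-2-{[(4-methoxybenzyl)oxy]methyl}-5-(propan-2-yl)-6-vinylcyclohexane-1-carboxylate
Conditions: K2CO3, DMF, rt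
Reagents that add atoms: none
Why: Carboxylate alkylation by the allylic bromide; the mild base should not trigger retro-aldol of the β-hydroxy acid.

Step 21
Reactants: 35
Product: 36 tert-butyl (5aR,6S,9R,9aS)-9-hydroxy-9-{[(4-methoxybenzyl)oxy]methyl}-1-oxo-6-(propan-2-yl)-1,3,5a,6,7,8,9,9a-octahydro-2-benzoxepine-4-carboxylate
Conditions: second-generation Hoveyda–Grubbs catalyst (5 mol %), toluene, 80 °C, dilute
Reagents that add atoms: none
Why: Ring-closing metathesis between the vinyl group and the 1,1-disubstituted acrylate alkene forms C-4=C-5 and the seven-membered lactone; the cis arms on ring A and loss of ethene favour closure and the ring fixes the alkene geometry.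

Step 22
Reactants: 36
Product: 37 tert-butyl (5aR,6S,9R,9aS)-9-hydroxy-9-(hydroxymethyl)-1-oxo-6-(propan-2-yl)-1,3,5a,6,7,8,9,9a-octahydro-2-benzoxepine-4-carboxylate
Conditions: DDQ, CH2Cl2/pH 7 buffer, 0 °C → rt
Reagents that add atoms: none
Why: Oxidative cleavage of the 4-methoxybenzyl ether (benzylic hydride abstraction, then hydrolysis); lactone, tert-butyl ester and enoate should be untouched.

Step 23
Reactants: 38 2,3-dibromoprop-1-ene; 26
Product: 39 1-{[(2-bromoprop-2-en-1-yl)oxy]methyl}-4-methoxybenzene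
Conditions: NaH, THF, 0 °C → rt
Reagents that add atoms: none
Why: Williamson etherification at the allylic bromide; the vinylic bromide stays for the coupling.

Step 24
Reactants: 39; 40 2-[(1E)-3,3-diethoxyprop-1-en-1-yl]-4,4,5,5-tetramethyl-1,3,2-dioxaborolane
Product: 42 (2E)-4-{[(4-methoxybenzyl)oxy]methyl}penta-2,4-dienal, via dienyl acetal 41 (not isolated)
Conditions: Pd(PPh3)4 (cat.), K2CO3, dioxane/H2O, 80 °C; then 1 M HCl, THF, rt
Reagents that add atoms: water, O
Why: Suzuki coupling of the vinyl bromide with the (E)-alkenylboronate with retention of geometry, then acetal hydrolysis to the conjugated dienal.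

Step 25
Reactants: 42; 43 ethyl 2-(diethoxyphosphoryl)prop-2-enoate; 26
Product: 45 ethyl (2E,4E)-2,5-bis{[(4-methoxybenzyl)oxy]methyl}hexa-2,4,5-trienoate, via phosphonate carbanion 44 (not isolated)
Conditions: 26, NaH, THF, 0 °C; 43; then 42, 0 °C → rt
Reagents that add atoms: none
Why: Tandem oxa-Michael addition and Horner–Wadsworth–Emmons olefination: the alkoxide of 26 adds to 43 and the resulting carbanion 44 olefinates the aldehyde; α-substituted phosphonoacetates place the ester trans to the chain, so the (2E)-isomer should dominate.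

Step 26
Reactants: 2; 46 prop-2-enoyl chloride
Product: 47 (4S)-3-acryloyl-4-benzyl-1,3-oxazolidin-2-one
Conditions: Et3N, LiCl, THF, −20 °C → rt
Reagents that add atoms: none
Why: N-Acylation of the oxazolidinone under mild amine and LiCl conditions that limit acrylate polymerisation.

Step 27
Reactants: 45; 47
Product: 48 ethyl (2E)-3-[(1R,6R)-6-{[(4S)-4-benzyl-2-oxo-1,3-oxazolidin-3-yl]carbonyl}-3-{[(4-methoxybenzyl)oxy]methyl}cyclohex-2-en-1-yl]-2-{[(4-methoxybenzyl)oxy]methyl}prop-2-enoate
Conditions: Et2AlCl (1.4 equiv), CH2Cl2, −78 → −30 °C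
Reagents that add atoms: none
Why: Auxiliary-controlled Lewis acid Diels–Alder reaction: the aluminium-chelated s-cis acyl imide is attacked on the face away from the benzyl group. The endo transition state, with the 1-substituent directing ortho and the 3-substituent para, should give the cis-1,6 adduct with (1R,6R) configuration. The ester-bearing end of the triene is fully substituted and should not act as the diene.

Step 28
Reactants: 48
Product: 49 ethyl (2E)-3-[(1R,6R)-6-[(ethylsulfanyl)carbonyl]-3-{[(4-methoxybenzyl)oxy]methyl}cyclohex-2-en-1-yl]-2-{[(4-methoxybenzyl)oxy]methyl}prop-2-enoate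
Conditions: EtSH, n-BuLi, THF, 0 °C
Reagents that add atoms: ethanethiol (as LiSEt), CCS
Why: Thiolate cleavage of the imide at the exocyclic carbonyl returns auxiliary 2; the weakly basic thiolate should leave the cis centre and the hindered enoate alone.

Step 29
Reactants: 49
Product: 50 ethyl (2E)-3-[(1R,6R)-6-acetyl-3-{[(4-methoxybenzyl)oxy]methyl}cyclohex-2-en-1-yl]-2-{[(4-methoxybenzyl)oxy]methyl}prop-2-enoate
Conditions: Me2CuLi, Et2O, −78 °C
Reagents that add atoms: lithium dimethylcuprate, [Li+].C[Cu-]C
Why: Acyl substitution of the thioester by the cuprate gives the methyl ketone; the β-substituted, α-branched enoate is a poor acceptor at −78 °C.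

Step 30
Reactants: 50
Product: 51 ethyl (2E)-3-[(1R,6R)-3-{[(4-methoxybenzyl)oxy]methyl}-6-(prop-1-en-2-yl)cyclohex-2-en-1-yl]-2-{[(4-methoxybenzyl)oxy]methyl}prop-2-enoate
Conditions: Zn, CH2Br2, TiCl4, THF/CH2Cl2, 0 °C → rt
Reagents that add atoms: dibromomethane, BrCBr
Why: Takai–Lombardo methylenation; the reagent is not basic, so the epimerisable cis α-centre of the ketone should be kept, and esters do not react.

Step 31
Reactants: 51
Product: 52 ethyl (2E)-3-[(1R,6S)-3-{[(4-methoxybenzyl)oxy]methyl}-6-(propan-2-yl)cyclohex-2-en-1-yl]-2-{[(4-methoxybenzyl)oxy]methyl}prop-2-enoate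
Conditions: H2 (1 atm), RhCl(PPh3)3 (cat.), benzene/EtOH, rt
Reagents that add atoms: none
Why: Homogeneous hydrogenation selective for the 1,1-disubstituted alkene over the two trisubstituted ones; benzyl-type ethers are not cleaved by this catalyst.

Step 32
Reactants: 52
Product: 53 (2E)-3-[(1R,6S)-3-{[(4-methoxybenzyl)oxy]methyl}-6-(propan-2-yl)cyclohex-2-en-1-yl]-2-{[(4-methoxybenzyl)oxy]methyl}prop-2-enoic acid
Conditions: LiOH, THF/MeOH/H2O, 40 °C
Reagents that add atoms: lithium hydroxide, [Li+].[OH-]
Why: Saponification of the ethyl enoate; allylic strain with the cis CH2O arm holds the doubly allylic C-1 hydrogen in the alkene plane, so it should not be removed.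

Step 33
Reactants: 53; 37
Product: 55 tert-butyl (5aR,6S,9R,9aS)-9-hydroxy-9-{[((2E)-3-[(1R,6S)-3-{[(4-methoxybenzyl)oxy]methyl}-6-(propan-2-yl)cyclohex-2-en-1-yl]-2-{[(4-methoxybenzyl)oxy]methyl}prop-2-enoyl)oxy]methyl}-1-oxo-6-(propan-2-yl)-1,3,5a,6,7,8,9,9a-octahydro-2-benzoxepine-4-carboxylate, via mixed anhydride 54 (not isolated)
Conditions: 2,4,6-Cl3C6H2COCl, Et3N, toluene, rt; then 37, DMAP, rt
Reagents that add atoms: none
Why: Yamaguchi esterification; only the primary hydroxyl of 37 should be acylated, and the in-plane C-1′ hydrogen of the activated acid resists γ-deprotonation.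

Step 34
Reactants: 55
Product: 56 (5aR,6S,9R,9aS)-9-hydroxy-9-[({(2E)-2-(hydroxymethyl)-3-[(1R,6S)-3-(hydroxymethyl)-6-(propan-2-yl)cyclohex-2-en-1-yl]prop-2-enoyl}oxy)methyl]-1-oxo-6-(propan-2-yl)-1,3,5a,6,7,8,9,9a-octahydro-2-benzoxepine-4-carboxylic acid
Conditions: TFA/CH2Cl2 (1:4), anisole, 0 °C → rt
Reagents that add atoms: none
Why: One acidolysis removes the tert-butyl ester (tert-butyl cation) and both 4-methoxybenzyl ethers (benzyl cation trapped by anisole); the tertiary carbinol is deactivated towards ionisation by its two electron-poor neighbours.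

## Compound list

1 | 3-methylbutanoyl chloride | CC(C)CC(=O)Cl | starting material
2 | (4S)-4-benzyl-1,3-oxazolidin-2-one | O=C1OC[C@H](Cc2ccccc2)N1 | starting material
3 | (4S)-4-benzyl-3-(3-methylbutanoyl)-1,3-oxazolidin-2-one | CC(C)CC(=O)N1[C@@H](Cc2ccccc2)COC1=O | intermediate
4 | tert-butyl prop-2-enoate | C=CC(=O)OC(C)(C)C | starting material
5 | tert-butyl (4S)-4-{[(4S)-4-benzyl-2-oxo-1,3-oxazolidin-3-yl]carbonyl}-5-methylhexanoate | CC(C)[C@H](CCC(=O)OC(C)(C)C)C(=O)N1[C@@H](Cc2ccccc2)COC1=O | intermediate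
6 | tert-butyl (4S)-4-(hydroxymethyl)-5-methylhexanoate | CC(C)[C@H](CCC(=O)OC(C)(C)C)CO | intermediate
7 | tert-butyl (4S)-4-formyl-5-methylhexanoate | CC(C)[C@H](CCC(=O)OC(C)(C)C)C=O | intermediate
8 | methyl [bis(2,2,2-trifluoroethoxy)phosphoryl]acetate | COC(=O)CP(=O)(OCC(F)(F)F)OCC(F)(F)F | starting material
9 | 7-tert-butyl 1-methyl (2Z,4S)-4-(propan-2-yl)hept-2-enedioate | CC(C)[C@H](CCC(=O)OC(C)(C)C)/C=C\C(=O)OC | intermediate
10 | tert-butyl (4S,5Z)-7-hydroxy-4-(propan-2-yl)hept-5-enoate | CC(C)[C@H](CCC(=O)OC(C)(C)C)/C=C\CO | intermediate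
11 | tert-butyl (4S,5Z)-7-acetoxy-4-(propan-2-yl)hept-5-enoate | CC(C)[C@H](CCC(=O)OC(C)(C)C)/C=C\COC(C)=O | intermediate
12 | (4S,5Z)-7-acetoxy-4-(propan-2-yl)hept-5-enoic acid | CC(C)[C@H](CCC(=O)O)/C=C\COC(C)=O | intermediate
13 | potassium 3-methoxy-3-oxopropanoate | COC(=O)CC(=O)[O-].[K+] | starting material
14 | 1-[(4S,5Z)-7-acetoxy-4-(propan-2-yl)hept-5-enoyl]imidazole | CC(C)[C@H](CCC(=O)n1ccnc1)/C=C\COC(C)=O | intermediate (not isolated)
15 | methyl (6S,7Z)-9-acetoxy-3-oxo-6-(propan-2-yl)non-7-enoate | CC(C)[C@H](CCC(=O)CC(=O)OC)/C=C\COC(C)=O | intermediate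
16 | methyl {2-[(3S,4Z)-6-acetoxy-3-(propan-2-yl)hex-4-en-1-yl]-1,3-dioxolan-2-yl}acetate | CC(C)[C@H](CCC1(CC(=O)OC)OCCO1)/C=C\COC(C)=O | intermediate
17 | {2-[(3S,4Z)-6-hydroxy-3-(propan-2-yl)hex-4-en-1-yl]-1,3-dioxolan-2-yl}acetic acid | CC(C)[C@H](CCC1(CC(=O)O)OCCO1)/C=C\CO | intermediate
18 | mixed anhydride of 17 with 2,4,6-trichlorobenzoic acid | CC(C)[C@H](CCC1(CC(=O)OC(=O)c2c(Cl)cc(Cl)cc2Cl)OCCO1)/C=C\CO | intermediate (not isolated)
19 | (10Z,12S)-12-(propan-2-yl)-1,4,8-trioxaspiro[4.9]tetradec-10-en-7-one | O=C1CC2(OCCO2)CC[C@@H](C(C)C)/C=C\CO1 | intermediate (key-step precursor)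
20 | tert-butyl(dimethyl){[(10Z,12S)-12-(propan-2-yl)-1,4,8-trioxaspiro[4.9]tetradeca-6,10-dien-7-yl]oxy}silane | CC(C)(C)[Si](C)(C)O/C1=C/C2(OCCO2)CC[C@@H](C(C)C)/C=C\CO1 | intermediate (not isolated)
21 | tert-butyldimethylsilyl (6S,7S,8S)-8-(propan-2-yl)-7-vinyl-1,4-dioxaspiro[4.5]decane-6-carboxylate | CC(C)[C@@H]1CCC2(OCCO2)[C@@H](C(=O)O[Si](C)(C)C(C)(C)C)[C@H]1C=C | intermediate (not isolated)
22 | (6S,7S,8S)-8-(propan-2-yl)-7-vinyl-1,4-dioxaspiro[4.5]decane-6-carboxylic acid | CC(C)[C@@H]1CCC2(OCCO2)[C@@H](C(=O)O)[C@H]1C=C | intermediate (key-step product)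
23 | [(6R,7S,8S)-8-(propan-2-yl)-7-vinyl-1,4-dioxaspiro[4.5]decan-6-yl]methanol | CC(C)[C@@H]1CCC2(OCCO2)[C@@H](CO)[C@H]1C=C | intermediate
24 | (2R,3S,4S)-2-(hydroxymethyl)-4-(propan-2-yl)-3-vinylcyclohexan-1-one | CC(C)[C@@H]1CCC(=O)[C@@H](CO)[C@H]1C=C | intermediate
25 | (2R,3S,4S)-4-(propan-2-yl)-2-{[(triethylsilyl)oxy]methyl}-3-vinylcyclohexan-1-one | CC(C)[C@@H]1CCC(=O)[C@@H](CO[Si](CC)(CC)CC)[C@H]1C=C | intermediate
26 | (4-methoxyphenyl)methanol | COc1ccc(CO)cc1 | starting material
27 | tributyl(iodomethyl)stannane | CCCC[Sn](CCCC)(CCCC)CI | starting material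
28 | tributyl{[(4-methoxybenzyl)oxy]methyl}stannane | CCCC[Sn](CCCC)(CCCC)COCc1ccc(OC)cc1 | intermediate
29 | {[(4-methoxybenzyl)oxy]methyl}lithium | [Li]COCc1ccc(OC)cc1 | intermediate (not isolated)
30 | (1R,2R,3S,4S)-1-{[(4-methoxybenzyl)oxy]methyl}-4-(propan-2-yl)-2-{[(triethylsilyl)oxy]methyl}-3-vinylcyclohexan-1-ol | CC(C)[C@@H]1CC[C@](O)(COCc2ccc(OC)cc2)[C@@H](CO[Si](CC)(CC)CC)[C@H]1C=C | intermediate (not isolated)
31 | (1R,2R,3S,4S)-2-(hydroxymethyl)-1-{[(4-methoxybenzyl)oxy]methyl}-4-(propan-2-yl)-3-vinylcyclohexan-1-ol | CC(C)[C@@H]1CC[C@](O)(COCc2ccc(OC)cc2)[C@@H](CO)[C@H]1C=C | intermediate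
32 | (1S,2R,5S,6S)-2-hydroxy-2-{[(4-methoxybenzyl)oxy]methyl}-5-(propan-2-yl)-6-vinylcyclohexane-1-carbaldehyde | CC(C)[C@@H]1CC[C@](O)(COCc2ccc(OC)cc2)[C@@H](C=O)[C@H]1C=C | intermediate (not isolated)
33 | (1S,2R,5S,6S)-2-hydroxy-2-{[(4-methoxybenzyl)oxy]methyl}-5-(propan-2-yl)-6-vinylcyclohexane-1-carboxylic acid | CC(C)[C@@H]1CC[C@](O)(COCc2ccc(OC)cc2)[C@@H](C(=O)O)[C@H]1C=C | intermediate
34 | tert-butyl 2-(bromomethyl)prop-2-enoate | C=C(CBr)C(=O)OC(C)(C)C | starting material
35 | 2-(tert-butoxycarbonyl)prop-2-en-1-yl (1S,2R,5S,6S)-2-hydroxy-2-{[(4-methoxybenzyl)oxy]methyl}-5-(propan-2-yl)-6-vinylcyclohexane-1-carboxylate | CC(C)[C@@H]1CC[C@](O)(COCc2ccc(OC)cc2)[C@@H](C(=O)OCC(=C)C(=O)OC(C)(C)C)[C@H]1C=C | intermediate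
36 | tert-butyl (5aR,6S,9R,9aS)-9-hydroxy-9-{[(4-methoxybenzyl)oxy]methyl}-1-oxo-6-(propan-2-yl)-1,3,5a,6,7,8,9,9a-octahydro-2-benzoxepine-4-carboxylate | CC(C)[C@@H]1CC[C@](O)(COCc2ccc(OC)cc2)[C@H]3C(=O)OCC(C(=O)OC(C)(C)C)=C[C@@H]13 | intermediate
37 | tert-butyl (5aR,6S,9R,9aS)-9-hydroxy-9-(hydroxymethyl)-1-oxo-6-(propan-2-yl)-1,3,5a,6,7,8,9,9a-octahydro-2-benzoxepine-4-carboxylate | CC(C)[C@@H]1CC[C@](O)(CO)[C@H]2C(=O)OCC(C(=O)OC(C)(C)C)=C[C@@H]12 | intermediate
38 | 2,3-dibromoprop-1-ene | C=C(Br)CBr | starting material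
39 | 1-{[(2-bromoprop-2-en-1-yl)oxy]methyl}-4-methoxybenzene | C=C(Br)COCc1ccc(OC)cc1 | intermediate
40 | 2-[(1E)-3,3-diethoxyprop-1-en-1-yl]-4,4,5,5-tetramethyl-1,3,2-dioxaborolane | CCOC(OCC)/C=C/B1OC(C)(C)C(C)(C)O1 | starting material
41 | 1-({[(3E)-5,5-diethoxy-2-methylidenepent-3-en-1-yl]oxy}methyl)-4-methoxybenzene | C=C(COCc1ccc(OC)cc1)/C=C/C(OCC)OCC | intermediate (not isolated)
42 | (2E)-4-{[(4-methoxybenzyl)oxy]methyl}penta-2,4-dienal | C=C(COCc1ccc(OC)cc1)/C=C/C=O | intermediate
43 | ethyl 2-(diethoxyphosphoryl)prop-2-enoate | C=C(C(=O)OCC)P(=O)(OCC)OCC | starting material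
44 | sodium salt of ethyl 2-(diethoxyphosphoryl)-3-[(4-methoxybenzyl)oxy]propanoate (C-2 carbanion) | [Na+].CCOC(=O)[C-](COCc1ccc(OC)cc1)P(=O)(OCC)OCC | intermediate (not isolated)
45 | ethyl (2E,4E)-2,5-bis{[(4-methoxybenzyl)oxy]methyl}hexa-2,4,5-trienoate | CCOC(=O)/C(COCc1ccc(OC)cc1)=C/C=C/C(=C)COCc1ccc(OC)cc1 | intermediate
46 | prop-2-enoyl chloride | C=CC(=O)Cl | starting material
47 | (4S)-3-acryloyl-4-benzyl-1,3-oxazolidin-2-one | C=CC(=O)N1[C@@H](Cc2ccccc2)COC1=O | intermediate
48 | ethyl (2E)-3-[(1R,6R)-6-{[(4S)-4-benzyl-2-oxo-1,3-oxazolidin-3-yl]carbonyl}-3-{[(4-methoxybenzyl)oxy]methyl}cyclohex-2-en-1-yl]-2-{[(4-methoxybenzyl)oxy]methyl}prop-2-enoate | CCOC(=O)/C(COCc1ccc(OC)cc1)=C/[C@H]1C=C(COCc2ccc(OC)cc2)CC[C@H]1C(=O)N1[C@@H](Cc2ccccc2)COC1=O | intermediate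
49 | ethyl (2E)-3-[(1R,6R)-6-[(ethylsulfanyl)carbonyl]-3-{[(4-methoxybenzyl)oxy]methyl}cyclohex-2-en-1-yl]-2-{[(4-methoxybenzyl)oxy]methyl}prop-2-enoate | CCOC(=O)/C(COCc1ccc(OC)cc1)=C/[C@H]1C=C(COCc2ccc(OC)cc2)CC[C@H]1C(=O)SCC | intermediate
50 | ethyl (2E)-3-[(1R,6R)-6-acetyl-3-{[(4-methoxybenzyl)oxy]methyl}cyclohex-2-en-1-yl]-2-{[(4-methoxybenzyl)oxy]methyl}prop-2-enoate | CCOC(=O)/C(COCc1ccc(OC)cc1)=C/[C@H]1C=C(COCc2ccc(OC)cc2)CC[C@H]1C(C)=O | intermediate
51 | ethyl (2E)-3-[(1R,6R)-3-{[(4-methoxybenzyl)oxy]methyl}-6-(prop-1-en-2-yl)cyclohex-2-en-1-yl]-2-{[(4-methoxybenzyl)oxy]methyl}prop-2-enoate | CCOC(=O)/C(COCc1ccc(OC)cc1)=C/[C@H]1C=C(COCc2ccc(OC)cc2)CC[C@H]1C(C)=C | intermediate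
52 | ethyl (2E)-3-[(1R,6S)-3-{[(4-methoxybenzyl)oxy]methyl}-6-(propan-2-yl)cyclohex-2-en-1-yl]-2-{[(4-methoxybenzyl)oxy]methyl}prop-2-enoate | CCOC(=O)/C(COCc1ccc(OC)cc1)=C/[C@H]1C=C(COCc2ccc(OC)cc2)CC[C@H]1C(C)C | intermediate
53 | (2E)-3-[(1R,6S)-3-{[(4-methoxybenzyl)oxy]methyl}-6-(propan-2-yl)cyclohex-2-en-1-yl]-2-{[(4-methoxybenzyl)oxy]methyl}prop-2-enoic acid | OC(=O)/C(COCc1ccc(OC)cc1)=C/[C@H]1C=C(COCc2ccc(OC)cc2)CC[C@H]1C(C)C | intermediate
54 | mixed anhydride of 53 with 2,4,6-trichlorobenzoic acid | O=C(OC(=O)/C(COCc1ccc(OC)cc1)=C/[C@H]1C=C(COCc2ccc(OC)cc2)CC[C@H]1C(C)C)c1c(Cl)cc(Cl)cc1Cl | intermediate (not isolated)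
55 | tert-butyl ester, bis(4-methoxybenzyl) ether of the target (full name in step 33) | CC(C)[C@@H]1CC[C@](O)(COC(=O)/C(=C/[C@H]2C=C(COCc3ccc(OC)cc3)CC[C@H]2C(C)C)COCc2ccc(OC)cc2)[C@H]2C(=O)OCC(C(=O)OC(C)(C)C)=C[C@@H]12 | intermediate
56 | (5aR,6S,9R,9aS)-9-hydroxy-9-[({(2E)-2-(hydroxymethyl)-3-[(1R,6S)-3-(hydroxymethyl)-6-(propan-2-yl)cyclohex-2-en-1-yl]prop-2-enoyl}oxy)methyl]-1-oxo-6-(propan-2-yl)-1,3,5a,6,7,8,9,9a-octahydro-2-benzoxepine-4-carboxylic acid | CC(C)[C@@H]1CC[C@](O)(COC(=O)/C(=C/[C@H]2C=C(CO)CC[C@H]2C(C)C)CO)[C@H]2C(=O)OCC(C(=O)O)=C[C@@H]12 | target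

## Step count and least certain steps

Total step count: 34. Longest linear sequence: 23 steps (steps 1–16, 18–22, 33 and 34). The key-step precursor 19 is reached in 12 steps.

**Step 13 (key step).** The dioxolane may be opened by the silyl triflate or lost by β-elimination while the ketene acetal forms, because the ketal oxygen sits β to the enolising carbon. Facial control could also erode if the ten-membered ring finds a second reactive conformer. Fallback: replace the ketal by a protected alcohol and enolise with amide base and in-situ silylation. Setting out from 15, NaBH4 reduction would give methyl (6S,7Z)-9-acetoxy-3-hydroxy-6-(propan-2-yl)non-7-enoate F1 as an epimer mixture. 4-Methoxybenzyl trichloroacetimidate with La(OTf)3 would give its 4-methoxybenzyl ether F2, LiOH the seco acid F3, and Yamaguchi closure the ten-membered lactone F4. LiN(iPr)2 with Me3SiCl at −78 °C and warming would give 2-[(4-methoxybenzyl)oxy]-4-(propan-2-yl)-3-vinylcyclohexane-1-carboxylic acid F5 with the same three ring centres as 22. LiAlH4 would give the primary alcohol F6, Et3SiCl its triethylsilyl ether F7, and DDQ the secondary alcohol F8. Dess–Martin oxidation of F8 returns to the route at 25.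

**Step 12.** Oligomerisation to diolides may compete because a ten-membered ring closes slowly, and the activated β-ketal acid may lose its ketal by elimination under amine base. Fallback: Mitsunobu macrolactonisation of 17 (PPh3, diisopropyl azodicarboxylate, toluene, high dilution). This activates the allylic alcohol instead of the acid and closes the ring by carboxylate attack at sp3 carbon. It leads directly to 19 and makes no new compound.

**Step 21.** Initiation at the hindered vinyl group next to two ring substituents may be slow, so the catalyst could decay or cross-metathesis dimers could form before the electron-poor 1,1-disubstituted alkene is engaged. Fallback: relay metathesis. Morita–Baylis–Hillman reaction of hex-5-enal with 4 would give tert-butyl 3-hydroxy-2-methylideneoct-7-enoate F9, and N-bromosuccinimide with Me2S would give tert-butyl (2Z)-2-(bromomethyl)octa-2,7-dienoate F10. Alkylation of 33 with F10 (K2CO3, DMF) would give the relay ester F11. The same catalyst should load at the terminal alkene of F11, expel cyclopentene to place the metal on the acrylate carbon, and close onto the vinyl group, returning to the route at 36.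

**Step 27.** The triene is conjugated to an ester and may be too poor a diene, so the dienophile could polymerise or selectivity could fall at the higher temperature needed. Fallback: use the more electron-rich acetal diene and build the side chain afterwards. Setting out from 39 and 40, the coupling of step 24 is worked up without acid and 41 is isolated. Its cycloaddition with 47 under Et2AlCl would give (4S)-4-benzyl-3-{[(1R,2S)-2-(diethoxymethyl)-4-{[(4-methoxybenzyl)oxy]methyl}cyclohex-3-en-1-yl]carbonyl}-1,3-oxazolidin-2-one F12. Brief treatment with PPTS in wet acetone would give the aldehyde F13, which is used at once in the oxa-Michael/olefination of step 25 with 43 and 26, returning to the route at 48.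

**Step 33.** Acylation of the neopentyl-type hydroxyl may be slow, and a long-lived activated acyl species could deconjugate or epimerise at C-1′ or transfer to the tertiary hydroxyl. Fallback: form the ester by carboxylate alkylation. Setting out from 37, PPh3 and diisopropyl azodicarboxylate would give the spiro-epoxide tert-butyl (5aR,6S,9R,9aS)-1-oxo-6-(propan-2-yl)-3,5a,6,7,8,9a-hexahydro-1H-spiro[2-benzoxepine-9,2′-oxirane]-4-carboxylate F14. Opening at its CH2 terminus by acid 53 with catalytic Cs2CO3 in DMF returns to the route at 55.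

## Further compounds

F0 | step 12 | none | none
F1 | step 13 | methyl (6S,7Z)-9-acetoxy-3-hydroxy-6-(propan-2-yl)non-7-enoate (C-3 epimers) | CC(C)[C@H](CCC(O)CC(=O)OC)/C=C\COC(C)=O
F2 | step 13 | methyl (6S,7Z)-9-acetoxy-3-[(4-methoxybenzyl)oxy]-6-(propan-2-yl)non-7-enoate | CC(C)[C@H](CCC(CC(=O)OC)OCc1ccc(OC)cc1)/C=C\COC(C)=O
F3 | step 13 | (6S,7Z)-9-hydroxy-3-[(4-methoxybenzyl)oxy]-6-(propan-2-yl)non-7-enoic acid | CC(C)[C@H](CCC(CC(=O)O)OCc1ccc(OC)cc1)/C=C\CO
F4 | step 13 | (7S,8Z)-4-[(4-methoxybenzyl)oxy]-7-(propan-2-yl)-3,4,5,6,7,10-hexahydro-2H-oxecin-2-one | O=C1CC(OCc2ccc(OC)cc2)CC[C@@H](C(C)C)/C=C\CO1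
F5 | step 13 | (1S,2S,3S)-6-[(4-methoxybenzyl)oxy]-3-(propan-2-yl)-2-vinylcyclohexane-1-carboxylic acid (C-6 epimers) | CC(C)[C@@H]1CCC(OCc2ccc(OC)cc2)[C@@H](C(=O)O)[C@H]1C=C
F6 | step 13 | [(1R,2S,3S)-6-[(4-methoxybenzyl)oxy]-3-(propan-2-yl)-2-vinylcyclohexyl]methanol | CC(C)[C@@H]1CCC(OCc2ccc(OC)cc2)[C@@H](CO)[C@H]1C=C
F7 | step 13 | triethyl{[(1R,2S,3S)-6-[(4-methoxybenzyl)oxy]-3-(propan-2-yl)-2-vinylcyclohexyl]methoxy}silane | CC(C)[C@@H]1CCC(OCc2ccc(OC)cc2)[C@@H](CO[Si](CC)(CC)CC)[C@H]1C=C
F8 | step 13 | (2R,3S,4S)-4-(propan-2-yl)-2-{[(triethylsilyl)oxy]methyl}-3-vinylcyclohexan-1-ol (C-1 epimers) | CC(C)[C@@H]1CCC(O)[C@@H](CO[Si](CC)(CC)CC)[C@H]1C=C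
F9 | step 21 | tert-butyl 3-hydroxy-2-methylideneoct-7-enoate | C=CCCCC(O)C(=C)C(=O)OC(C)(C)C
F10 | step 21 | tert-butyl (2Z)-2-(bromomethyl)octa-2,7-dienoate | C=CCCC/C=C(\CBr)C(=O)OC(C)(C)C
F11 | step 21 | (2E)-2-(tert-butoxycarbonyl)octa-2,7-dien-1-yl (1S,2R,5S,6S)-2-hydroxy-2-{[(4-methoxybenzyl)oxy]methyl}-5-(propan-2-yl)-6-vinylcyclohexane-1-carboxylate | CC(C)[C@@H]1CC[C@](O)(COCc2ccc(OC)cc2)[C@@H](C(=O)OC/C(=C\CCCC=C)C(=O)OC(C)(C)C)[C@H]1C=C
F12 | step 27 | (4S)-4-benzyl-3-{[(1R,2S)-2-(diethoxymethyl)-4-{[(4-methoxybenzyl)oxy]methyl}cyclohex-3-en-1-yl]carbonyl}-1,3-oxazolidin-2-one | CCOC(OCC)[C@H]1C=C(COCc2ccc(OC)cc2)CC[C@H]1C(=O)N1[C@@H](Cc2ccccc2)COC1=O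
F13 | step 27 | (1S,6R)-6-{[(4S)-4-benzyl-2-oxo-1,3-oxazolidin-3-yl]carbonyl}-3-{[(4-methoxybenzyl)oxy]methyl}cyclohex-2-ene-1-carbaldehyde | O=C[C@H]1C=C(COCc2ccc(OC)cc2)CC[C@H]1C(=O)N1[C@@H](Cc2ccccc2)COC1=O
F14 | step 33 | tert-butyl (5aR,6S,9R,9aS)-1-oxo-6-(propan-2-yl)-3,5a,6,7,8,9a-hexahydro-1H-spiro[2-benzoxepine-9,2′-oxirane]-4-carboxylate | CC(C)[C@@H]1CC[C@]2(CO2)[C@H]2C(=O)OCC(C(=O)OC(C)(C)C)=C[C@@H]12
A1 | alternative 1 | protected cyclohexane-fused oxepinone (silyl ether, 2-(trimethylsilyl)ethyl ester) | CC(C)[C@@H]1CC[C@](O)(CO[Si](C)(C)C(C)(C)C)[C@H]2C(=O)OCC(C(=O)OCC[Si](C)(C)C)=C[C@@H]12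
A2 | alternative 1 | diene ester precursor of A1 | CC(C)[C@@H]1CC[C@](O)(CO[Si](C)(C)C(C)(C)C)[C@@H](C(=O)OCC(=C)C(=O)OCC[Si](C)(C)C)[C@H]1C=C
A3 | alternative 2 | (S)-cryptone, (4S)-4-(propan-2-yl)cyclohex-2-en-1-one | CC(C)[C@@H]1CCC(=O)C=C1
A4 | alternative 2 | acetylene | C#C
A5 | alternative 2 | cis-fused 5-(propan-2-yl)bicyclo[4.2.0]oct-7-en-2-one, cyclobutene anti to isopropyl | CC(C)[C@@H]1CCC(=O)[C@H]2C=C[C@@H]12
A6 | alternative 3 | tert-butyl({(3E)-5-[(4-methoxybenzyl)oxy]-2-methylidenepent-3-en-1-yl}oxy)dimethylsilane | COc1ccc(COC/C=C/C(=C)CO[Si](C)(C)C(C)(C)C)cc1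
A7 | alternative 3 | 3-acryloyl-1,3-oxazolidin-2-one | C=CC(=O)N1CCOC1=O
A8 | alternative 3 | cis-3,4-disubstituted cyclohexene imide | COc1ccc(COC[C@H]2C=C(CO[Si](C)(C)C(C)(C)C)CC[C@H]2C(=O)N3CCOC3=O)cc1
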